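**Plan**

- Rings are lettered A (2,4,6-trihydroxyphenyl end) to E (3,4,5-trihydroxyphenoxy end). The retrosynthesis first cuts ten O–CH3 bonds and one O–CH2CH3 bond, then cuts ring B at C1–C2, C4–C5 and C5–C6.
- Enabling feature: ring B is a 1,3,4,5-tetraoxygenated benzene. Its C1–O (ether to ring A) can arrive on the sp carbon of an aryl ethynyl ether, its C4–O (ether to ring C) on the sp3 carbon of a cyclobutenone, its C3–O as the enol ether of that cyclobutenone, and its C5–OH as the ketene carbonyl oxygen.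
- The cyclobutenone is cut into an aryloxyketene (CDE phenol plus a bromoacetate) and ethoxyacetylene. The CDE phenol is cut at its two diaryl ether C–O bonds, each between a hindered 2,6-dimethoxyphenol oxygen and an unhindered arylboron carbon.
- Forward: rings E and D are joined, then ring C (two Chan–Lam–Evans couplings), then phenol, acid and cyclobutenone. Ring A is made separately into its ethynyl ether. Ring B is the only ring formed in the route and arises last, followed by global dealkylation.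
- Stereochemistry: the target is achiral. The sp3 centre of the cyclobutenone is racemic and becomes an aromatic carbon.

Key step: step 9

Remark: Ar(A) = 2,4,6-trimethoxyphenyl and Ar(CDE) = 4-[3,5-dimethoxy-4-(3,4,5-trimethoxyphenoxy)phenoxy]-3,5-dimethoxyphenyl; compounds 21, 23 and 25 are racemates whose single sp3 centre is written without a descriptor.

**Route**

Step 1
Reactants: 1 2,4,6-trimethoxyphenol
Product: 2 2-{[(E)-1,2-dichloroethenyl]oxy}-1,3,5-trimethoxybenzene
Conditions: Cl2C=CHCl (2 equiv), K2CO3, DMF, 70 °C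
Reagents that add atoms: trichloroethylene, ClC=C(Cl)Cl
Why: The potassium phenoxide adds anti to dichloroacetylene formed in situ from trichloroethylene, the standard preparation of aryl (E)-1,2-dichlorovinyl ethers, which tolerates two ortho substituents.

Step 2
Reactants: 2 2-{[(E)-1,2-dichloroethenyl]oxy}-1,3,5-trimethoxybenzene
Product: 5 2-(ethynyloxy)-1,3,5-trimethoxybenzene (ring A ethynyl ether), via chloroalkynyl ether 3 (not isolated), via lithium acetylide 4 (not isolated)
Conditions: n-BuLi (2.2 equiv), THF, −78 → −40 °C; MeOH, −78 °C; kept cold in solution and used at once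
Reagents that add atoms: none
Why: Greene-type ynol ether synthesis, in which n-BuLi eliminates HCl to the chloroalkyne and exchanges the remaining chlorine for lithium, and cold protonation releases the terminal alkyne (any ring lithiation is undone by the same quench).

Step 3
Reactants: 6 4-bromo-2,6-dimethoxyphenol; 7 (3,4,5-trimethoxyphenyl)boronic acid
Product: 8 5-bromo-1,3-dimethoxy-2-(3,4,5-trimethoxyphenoxy)benzene (DE bromide)
Conditions: 7 (2 equiv), Cu(OAc)2 (1.5 equiv), pyridine, 4 Å molecular sieves, CH2Cl2, air, rt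
Reagents that add atoms: none
Why: Chan–Lam–Evans O-arylation with divalent copper at room temperature couples di-ortho-substituted phenols with electron-rich arylboronic acids and leaves the aryl bromide untouched, which a hot Ullmann coupling of a bromophenol would not.

Step 4
Reactants: 8 5-bromo-1,3-dimethoxy-2-(3,4,5-trimethoxyphenoxy)benzene
Product: 11 [3,5-dimethoxy-4-(3,4,5-trimethoxyphenoxy)phenyl]boronic acid (DE boronic acid), via aryllithium 9 (not isolated), via lithium triisopropoxyborate 10 (not isolated)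
Conditions: n-BuLi, THF, −78 °C; B(Oi-Pr)3, −78 °C → rt; 1 M HCl
Reagents that add atoms: triisopropyl borate, CC(C)OB(OC(C)C)OC(C)C; water, O
Why: Bromine–lithium exchange on an electron-rich aryl bromide, borate trapping and hydrolysis is the standard route to an arylboronic acid, and the ether groups are inert at −78 °C.

Step 5
Reactants: 11 [3,5-dimethoxy-4-(3,4,5-trimethoxyphenoxy)phenyl]boronic acid; 6 4-bromo-2,6-dimethoxyphenol
Product: 12 5-bromo-2-[3,5-dimethoxy-4-(3,4,5-trimethoxyphenoxy)phenoxy]-1,3-dimethoxybenzene (CDE bromide)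
Conditions: 11 (1.5 equiv), Cu(OAc)2 (1.5 equiv), pyridine, 4 Å molecular sieves, CH2Cl2, air, rt
Reagents that add atoms: none
Why: The same Chan–Lam–Evans coupling as in step 3, again with the hindered phenol oxygen as nucleophile and an unhindered meta-dimethoxy arylboronic acid, gives the trimer with bromine kept as the handle for the phenol.

Step 6
Reactants: 12 5-bromo-2-[3,5-dimethoxy-4-(3,4,5-trimethoxyphenoxy)phenoxy]-1,3-dimethoxybenzene
Product: 15 4-[3,5-dimethoxy-4-(3,4,5-trimethoxyphenoxy)phenoxy]-3,5-dimethoxyphenol (CDE phenol), via aryllithium 13 (not isolated), via lithium trimethoxyborate 14 (not isolated)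
Conditions: n-BuLi, THF, −78 °C; B(OMe)3, −78 °C → rt; AcOH, 30% aq. H2O2, 0 °C → rt
Reagents that add atoms: hydrogen peroxide, OO
Why: Lithiation, borylation and oxidation of the borate in the same flask (aryl shift from boron to oxygen) is a routine conversion of an aryl bromide into a phenol.

Step 7
Reactants: 15 4-[3,5-dimethoxy-4-(3,4,5-trimethoxyphenoxy)phenoxy]-3,5-dimethoxyphenol
Product: 17 2-[Ar(CDE)oxy]acetic acid, via methyl ester 16 (not isolated)
Conditions: BrCH2CO2Me, K2CO3, DMF, rt; then LiOH, THF/H2O, rt; 1 M HCl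
Reagents that add atoms: methyl bromoacetate, COC(=O)CBr; lithium hydroxide, [Li+].[OH-]
Why: Williamson O-alkylation of the unhindered phenol with an α-bromo ester and saponification in the same flask give the aryloxyacetic acid that serves as ketene precursor.

Step 8
Reactants: 17 2-[Ar(CDE)oxy]acetic acid; 18 ethoxyacetylene
Product: 21 racemic 4-[Ar(CDE)oxy]-3-ethoxycyclobut-2-en-1-one, via acid chloride 19 (not isolated), via aryloxyketene 20 (not isolated)
Conditions: (COCl)2, cat. DMF, CH2Cl2, 0 °C → rt, concentrate; then slow addition to 18 (3 equiv), Et3N, CH2Cl2/hexane, 0 °C → rt; rapid chromatography on Et3N-deactivated silica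
Reagents that add atoms: none
Why: Dehydrochlorination of the acid chloride gives the aryloxyketene, which undergoes the known thermal [2+2] cycloaddition with ethoxyacetylene; the terminal alkyne carbon bonds to the ketene carbonyl carbon, so the ethoxy carbon is joined to the aryloxy carbon, whose new sp3 centre is racemic and is lost in step 9.

Step 9
Reactants: 21 racemic 4-[Ar(CDE)oxy]-3-ethoxycyclobut-2-en-1-one; 5 2-(ethynyloxy)-1,3,5-trimethoxybenzene
Product: 26 3-ethoxy-2-[Ar(CDE)oxy]-5-(2,4,6-trimethoxyphenoxy)phenol (pentamer with ring B as 3-ethoxy-5-hydroxy), via vinylketene 22 (not isolated), via vinylcyclobutenone 23 (not isolated), via dienylketene 24 (not isolated), via cyclohexadienone 25 (not isolated)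
Conditions: 5 (2–3 equiv), PhMe, 80 °C, slow addition of 21, then 110 °C, Ar
Reagents that add atoms: none
Why: Heating opens 21 by conrotatory 4π cleavage of its C1–C4 bond (the C4 aryloxy donor rotates outward and lowers the barrier) to vinylketene 22; ynol ether 5 adds across the ketene C=C in a [2+2] cycloaddition to give 23, which reopens to dienylketene 24 and closes to cyclohexadienone 25, whose enolization gives phenol 26. The closest known reaction is the Danheiser benzannulation of cyclobutenones with alkoxyacetylenes to 3-alkoxyphenols; the oxygenated cyclobutenone and the aryl ethynyl ether are new substrates for it and have not been tested. Ring B, the only ring formed, closes by thermal disrotatory 6π electrocyclization of 24, which makes the C4–C5 bond after the [2+2] step has made C5–C6 and C1–C2. No stereocentre is created in 26, because the sp3 carbons of 21, 23 and 25 are racemic and all become aromatic carbons. The step needs regiocontrol in the [2+2] addition, and the polarization of the ynol ether should secure it: its nucleophilic terminal carbon bonds to the electrophilic ketene carbonyl carbon, so the carbon bearing the ring A oxygen ends up para to C4 and meta to the new hydroxyl. It also needs the alkyne to outrun ketene dimerization and acylation of 26 by 22, which slow addition of 21 to an excess of the easily made alkyne 5 is meant to ensure.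

Step 10
Reactants: 26 3-ethoxy-2-[Ar(CDE)oxy]-5-(2,4,6-trimethoxyphenoxy)phenol
Product: 27 2-[4-[4-[4-(3,4,5-trihydroxyphenoxy)-3,5-dihydroxyphenoxy]-3,5-dihydroxyphenoxy]-3,5-dihydroxyphenoxy]benzene-1,3,5-triol (target)
Conditions: BBr3 (excess), CH2Cl2, −78 °C → rt; H2O, 0 °C; reversed-phase chromatography under Ar
Reagents that add atoms: none
Why: BBr3 cleaves aryl methyl and aryl ethyl ethers by bromide attack on the O-alkyl carbon of the boron-complexed ether, whereas the four diaryl ether bonds offer no sp3 carbon and should survive.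

**Compound list**

1 | 2,4,6-trimethoxyphenol | COc1cc(OC)c(O)c(OC)c1 | starting material
2 | 2-{[(E)-1,2-dichloroethenyl]oxy}-1,3,5-trimethoxybenzene | Cl/C=C(/Cl)Oc1c(OC)cc(OC)cc1OC | intermediate
3 | 2-[(chloroethynyl)oxy]-1,3,5-trimethoxybenzene | ClC#COc1c(OC)cc(OC)cc1OC | intermediate (not isolated)
4 | lithium (2,4,6-trimethoxyphenoxy)acetylide | [Li]C#COc1c(OC)cc(OC)cc1OC | intermediate (not isolated)
5 | 2-(ethynyloxy)-1,3,5-trimethoxybenzene | C#COc1c(OC)cc(OC)cc1OC | intermediate
6 | 4-bromo-2,6-dimethoxyphenol | COc1cc(Br)cc(OC)c1O | starting material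
7 | (3,4,5-trimethoxyphenyl)boronic acid | COc1cc(B(O)O)cc(OC)c1OC | starting material
8 | 5-bromo-1,3-dimethoxy-2-(3,4,5-trimethoxyphenoxy)benzene | COc1cc(Br)cc(OC)c1Oc1cc(OC)c(OC)c(OC)c1 | intermediate
9 | [3,5-dimethoxy-4-(3,4,5-trimethoxyphenoxy)phenyl]lithium | [Li]c1cc(OC)c(Oc2cc(OC)c(OC)c(OC)c2)c(OC)c1 | intermediate (not isolated)
10 | lithium [3,5-dimethoxy-4-(3,4,5-trimethoxyphenoxy)phenyl]triisopropoxyborate | [Li+].CC(C)O[B-](OC(C)C)(OC(C)C)c1cc(OC)c(Oc2cc(OC)c(OC)c(OC)c2)c(OC)c1 | intermediate (not isolated)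
11 | [3,5-dimethoxy-4-(3,4,5-trimethoxyphenoxy)phenyl]boronic acid | OB(O)c1cc(OC)c(Oc2cc(OC)c(OC)c(OC)c2)c(OC)c1 | intermediate
12 | 5-bromo-2-[3,5-dimethoxy-4-(3,4,5-trimethoxyphenoxy)phenoxy]-1,3-dimethoxybenzene | COc1cc(Br)cc(OC)c1Oc1cc(OC)c(Oc2cc(OC)c(OC)c(OC)c2)c(OC)c1 | intermediate
13 | Ar(CDE)lithium | [Li]c1cc(OC)c(Oc2cc(OC)c(Oc3cc(OC)c(OC)c(OC)c3)c(OC)c2)c(OC)c1 | intermediate (not isolated)
14 | lithium Ar(CDE)trimethoxyborate | [Li+].CO[B-](OC)(OC)c1cc(OC)c(Oc2cc(OC)c(Oc3cc(OC)c(OC)c(OC)c3)c(OC)c2)c(OC)c1 | intermediate (not isolated)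
15 | 4-[3,5-dimethoxy-4-(3,4,5-trimethoxyphenoxy)phenoxy]-3,5-dimethoxyphenol | Oc1cc(OC)c(Oc2cc(OC)c(Oc3cc(OC)c(OC)c(OC)c3)c(OC)c2)c(OC)c1 | intermediate
16 | methyl 2-[Ar(CDE)oxy]acetate | COC(=O)COc1cc(OC)c(Oc2cc(OC)c(Oc3cc(OC)c(OC)c(OC)c3)c(OC)c2)c(OC)c1 | intermediate (not isolated)
17 | 2-[Ar(CDE)oxy]acetic acid | OC(=O)COc1cc(OC)c(Oc2cc(OC)c(Oc3cc(OC)c(OC)c(OC)c3)c(OC)c2)c(OC)c1 | intermediate
18 | ethoxyacetylene (ethoxyethyne) | CCOC#C | starting material
19 | 2-[Ar(CDE)oxy]acetyl chloride | ClC(=O)COc1cc(OC)c(Oc2cc(OC)c(Oc3cc(OC)c(OC)c(OC)c3)c(OC)c2)c(OC)c1 | intermediate (not isolated)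
20 | [Ar(CDE)oxy]ketene | O=C=COc1cc(OC)c(Oc2cc(OC)c(Oc3cc(OC)c(OC)c(OC)c3)c(OC)c2)c(OC)c1 | intermediate (not isolated)
21 | racemic 4-[Ar(CDE)oxy]-3-ethoxycyclobut-2-en-1-one | CCOC1=CC(=O)C1Oc1cc(OC)c(Oc2cc(OC)c(Oc3cc(OC)c(OC)c(OC)c3)c(OC)c2)c(OC)c1 | intermediate
22 | (3Z)-4-[Ar(CDE)oxy]-3-ethoxybuta-1,3-dien-1-one (vinylketene, aryloxy trans to the ketene carbon) | O=C=C/C(OCC)=C/Oc1cc(OC)c(Oc2cc(OC)c(Oc3cc(OC)c(OC)c(OC)c3)c(OC)c2)c(OC)c1 | intermediate (not isolated)
23 | racemic 3-[Ar(A)oxy]-4-{(Z)-2-[Ar(CDE)oxy]-1-ethoxyethenyl}cyclobut-2-en-1-one | O=C1C=C(Oc2c(OC)cc(OC)cc2OC)C1/C(OCC)=C/Oc1cc(OC)c(Oc2cc(OC)c(Oc3cc(OC)c(OC)c(OC)c3)c(OC)c2)c(OC)c1 | intermediate (not isolated)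
24 | (3E,5Z)-3-[Ar(A)oxy]-6-[Ar(CDE)oxy]-5-ethoxyhexa-1,3,5-trien-1-one (dienylketene, C2 and C5 cis on the C3=C4 bond) | O=C=C/C(Oc1c(OC)cc(OC)cc1OC)=C\C(OCC)=C\Oc1cc(OC)c(Oc2cc(OC)c(Oc3cc(OC)c(OC)c(OC)c3)c(OC)c2)c(OC)c1 | intermediate (not isolated)
25 | racemic 3-[Ar(A)oxy]-6-[Ar(CDE)oxy]-5-ethoxycyclohexa-2,4-dien-1-one | O=C1C=C(Oc2c(OC)cc(OC)cc2OC)C=C(OCC)C1Oc1cc(OC)c(Oc2cc(OC)c(Oc3cc(OC)c(OC)c(OC)c3)c(OC)c2)c(OC)c1 | intermediate (not isolated)
26 | 3-ethoxy-2-[Ar(CDE)oxy]-5-(2,4,6-trimethoxyphenoxy)phenol | COc1cc(OC)c(Oc2cc(OCC)c(Oc3cc(OC)c(Oc4cc(OC)c(Oc5cc(OC)c(OC)c(OC)c5)c(OC)c4)c(OC)c3)c(O)c2)c(OC)c1 | intermediate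
27 | 2-[4-[4-[4-(3,4,5-trihydroxyphenoxy)-3,5-dihydroxyphenoxy]-3,5-dihydroxyphenoxy]-3,5-dihydroxyphenoxy]benzene-1,3,5-triol | Oc1cc(O)c(Oc2cc(O)c(Oc3cc(O)c(Oc4cc(O)c(Oc5cc(O)c(O)c(O)c5)c(O)c4)c(O)c3)c(O)c2)c(O)c1 | target

**Step count and risks**

Total: 10 steps. Longest linear sequence: 8 steps (steps 3 to 10, from 6 and 7); the ring A branch (steps 1 and 2) joins at step 9.

Step 9. Vinylketene 22 may be consumed by dimerization or by acylating phenol 26 before it meets the alkyne, or the terminal ynol ether 5 may polymerize at the temperature needed for ring opening. The fallback no longer builds ring B but brings it in as a preformed ring, continuing the diaryl ether chemistry of steps 3 to 6. It sets out from bromide 12. Lithiation and borylation as in step 4 would give the CDE boronic acid F1. Chan–Lam–Evans coupling of F1 with phenol 6 would give the tetramer bromide F2, and a second lithiation and borylation the tetramer boronic acid F3. Coupling of F3 with 2,4,6-trimethoxyphenol 1 would give the dodecamethyl ether F4 of the target, and BBr3 as in step 10 returns to the route at 27.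

Step 8. Aryloxyketene 20 may dimerize or be intercepted by amine-derived species faster than it adds to the only moderately nucleophilic ethoxyacetylene, and the enol ether of 21 may hydrolyse during isolation. The fallback reaches the same vinylketene 22 without a cyclobutenone, by 1,4-dehydrochlorination of a β-ethoxy unsaturated acid chloride, a known way to vinylketenes. It sets out from phenol 15. Base-mediated alkylation with ethyl 4-chloroacetoacetate would give the keto ester F5, and triethyl orthoformate with cat. H2SO4 in EtOH the enol ether ester F6. LiOH would give the acid F7 and (COCl)2 the acid chloride F8. Et3N in warm toluene containing alkyne 5 would then remove HCl across the γ-carbon and the carbonyl to give 22, which continues through 23, 24 and 25 and comes back to the route at 26.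

Step 10. The pyrogallol and phloroglucinol rings may oxidize in air during aqueous work-up and chromatography, and the product may co-elute with partly dealkylated material. The fallback derivatizes, purifies and releases. It sets out from 26: after the BBr3 treatment the crude polyphenol is peracetylated (Ac2O, pyridine) to the dodecaacetate F9, which is stable to air and silica and separable from incompletely cleaved congeners. Acidic methanolysis (HCl from AcCl in degassed MeOH) would then give 27.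

**Further compounds**

F1 | step 9 | Ar(CDE)boronic acid | OB(O)c1cc(OC)c(Oc2cc(OC)c(Oc3cc(OC)c(OC)c(OC)c3)c(OC)c2)c(OC)c1
F2 | step 9 | 5-bromo-2-[Ar(CDE)oxy]-1,3-dimethoxybenzene (tetramer bromide) | COc1cc(Br)cc(OC)c1Oc1cc(OC)c(Oc2cc(OC)c(Oc3cc(OC)c(OC)c(OC)c3)c(OC)c2)c(OC)c1
F3 | step 9 | {4-[Ar(CDE)oxy]-3,5-dimethoxyphenyl}boronic acid (tetramer boronic acid) | OB(O)c1cc(OC)c(Oc2cc(OC)c(Oc3cc(OC)c(Oc4cc(OC)c(OC)c(OC)c4)c(OC)c3)c(OC)c2)c(OC)c1
F4 | step 9 | dodecamethyl ether of the target | COc1cc(OC)c(Oc2cc(OC)c(Oc3cc(OC)c(Oc4cc(OC)c(Oc5cc(OC)c(OC)c(OC)c5)c(OC)c4)c(OC)c3)c(OC)c2)c(OC)c1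
F5 | step 8 | ethyl 4-[Ar(CDE)oxy]-3-oxobutanoate | CCOC(=O)CC(=O)COc1cc(OC)c(Oc2cc(OC)c(Oc3cc(OC)c(OC)c(OC)c3)c(OC)c2)c(OC)c1
F6 | step 8 | ethyl (E)-4-[Ar(CDE)oxy]-3-ethoxybut-2-enoate | CCOC(=O)/C=C(/OCC)COc1cc(OC)c(Oc2cc(OC)c(Oc3cc(OC)c(OC)c(OC)c3)c(OC)c2)c(OC)c1
F7 | step 8 | (E)-4-[Ar(CDE)oxy]-3-ethoxybut-2-enoic acid | OC(=O)/C=C(/OCC)COc1cc(OC)c(Oc2cc(OC)c(Oc3cc(OC)c(OC)c(OC)c3)c(OC)c2)c(OC)c1
F8 | step 8 | (E)-4-[Ar(CDE)oxy]-3-ethoxybut-2-enoyl chloride | ClC(=O)/C=C(/OCC)COc1cc(OC)c(Oc2cc(OC)c(Oc3cc(OC)c(OC)c(OC)c3)c(OC)c2)c(OC)c1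
F9 | step 10 | dodecaacetate of the target | CC(=O)Oc1cc(OC(C)=O)c(Oc2cc(OC(C)=O)c(Oc3cc(OC(C)=O)c(Oc4cc(OC(C)=O)c(Oc5cc(OC(C)=O)c(OC(C)=O)c(OC(C)=O)c5)c(OC(C)=O)c4)c(OC(C)=O)c3)c(OC(C)=O)c2)c(OC(C)=O)c1
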